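The (2R,3R)-dibenzylbutanediol core is read as a reduced butenolide. b2 and b3 are lactone C4 and C3, their CH2OH carbons are C5 and C2, and each carries one arylmethyl arm, b1 to guaiacyl ring A and b4 to ring B of the dihydrobenzofuran. One flask joins three fragments. A lithiated ring A dithioacetal adds to C4 of (5R)-menthyloxybutenolide and the enolate is benzylated at C3 by the ring B bromide, which makes bonds b1–b2 and b3–b4 and both core stereocentres. The electrophile is an enantiopure (2S,3R)-5-bromomethyl-dihydrobenzofuran, built by iridium-catalysed etherification and oxygenative radical cyclisation. Its CH2OH is masked as a pivalate that the later LiAlH4 reduction removes.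

Key step: step 12

Labels: ring A is the far guaiacyl ring, ring B the benzo ring of the dihydrobenzofuran, ring C its 2-aryl group. The chain reads ring A–b1H2–b2H(CH2OH)–b3H(CH2OH)–b4H2–ring B. The target is (R) at b2 and b3 and (2S,3R), that is trans, in the dihydrobenzofuran.

Assumption: in step 7 the (Sa,Sc,Sc) antipode of the phosphoramidite is taken to deliver the (S)-ether; if a test run shows the opposite sense of induction, the mirror-image ligand, equally available, is used and nothing else changes.

Step 1
Reactants: 1 furfural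
Product: 3 5-hydroxyfuran-2(5H)-one (racemic hemiacetal), via furfural endoperoxide 2 (not isolated)
Conditions: O2, visible light, rose bengal (C20H2Cl4I4Na2O5, cat), MeOH, 20 °C
Reagents that add atoms: dioxygen O=O
Why: Dye-sensitised photooxygenation, in which singlet oxygen adds across the furan in a [4+2] cycloaddition and methanol strips the formyl group from endoperoxide 2 as its formate ester, leaving the configurationally labile hydroxybutenolide.

Step 2
Reactants: 3 5-hydroxyfuran-2(5H)-one; 4 (−)-menthol
Product: 5 (5R)-5-(l-menthyloxy)furan-2(5H)-one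
Conditions: p-toluenesulfonic acid monohydrate (cat), toluene, reflux, Dean–Stark trap; crystallisation from hexane, mother liquor re-equilibrated with the same acid and crystallised again
Reagents that add atoms: none
Why: Acid-catalysed acetalisation gives both C5 epimers, which interconvert under acid, and only the (5R) epimer of the l-menthyl series crystallises, so crystallisation with recycling sets C5 under control of the menthyl stereocentres.

Step 3
Reactants: 6 4-benzyloxy-3-methoxybenzaldehyde (O-benzylvanillin)
Product: 7 4-benzyloxy-3-methoxybenzaldehyde bis(phenylthio)acetal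
Conditions: PhSH (2.1 equiv), BF3·OEt2 (0.2 equiv), CH2Cl2, 0 °C
Reagents that add atoms: thiophenol Sc1ccccc1
Why: Lewis-acid-catalysed dithioacetalisation of an electron-rich aromatic aldehyde is fast at 0 °C and leaves the benzyl ether untouched.

Step 4
Reactants: 6 4-benzyloxy-3-methoxybenzaldehyde
Product: 8 ethyl (E)-3-(4-benzyloxy-3-methoxyphenyl)acrylate
Conditions: (EtO)2P(O)CH2CO2Et, NaH, THF, 0 °C to rt
Reagents that add atoms: triethyl phosphonoacetate CCOC(=O)CP(=O)(OCC)OCC
Why: Horner–Wadsworth–Emmons olefination with a stabilised phosphonate should give the (E)-cinnamate with high selectivity.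

Step 5
Reactants: 8 ethyl (E)-3-(4-benzyloxy-3-methoxyphenyl)acrylate
Product: 9 (E)-3-(4-benzyloxy-3-methoxyphenyl)prop-2-en-1-ol
Conditions: i-Bu2AlH (2.2 equiv), CH2Cl2, −78 °C; aqueous work-up
Reagents that add atoms: none
Why: 1,2-Reduction of an α,β-unsaturated ester with i-Bu2AlH at low temperature ends at the (E)-allylic alcohol without touching the alkene.

Step 6
Reactants: 9 (E)-3-(4-benzyloxy-3-methoxyphenyl)prop-2-en-1-ol
Product: 10 (E)-3-(4-benzyloxy-3-methoxyphenyl)prop-2-en-1-yl methyl carbonate
Conditions: ClCO2Me, pyridine, CH2Cl2, 0 °C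
Reagents that add atoms: methyl chloroformate COC(=O)Cl
Why: O-Acylation with a chloroformate installs the leaving group needed for metal-catalysed allylic substitution.

Step 7
Reactants: 10 (E)-cinnamyl methyl carbonate; 11 5-iodovanillin
Product: 13 4-{[(1S)-1-(4-benzyloxy-3-methoxyphenyl)prop-2-en-1-yl]oxy}-3-iodo-5-methoxybenzaldehyde, via sodium phenoxide of 5-iodovanillin 12 (not isolated)
Conditions: 11 (1.5 equiv), NaH (1.0 equiv), THF, 0 °C; then 10, [Ir(cod)Cl]2 (2 mol%), (Sa,Sc,Sc)-O,O'-(1,1'-binaphthalene-2,2'-diyl) N,N-bis(1-phenylethyl)phosphoramidite (4 mol%), catalyst pre-activated with n-PrNH2 at 50 °C and freed of volatiles, THF, rt, stopped at full conversion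
Reagents that add atoms: none
Why: Iridium-catalysed asymmetric allylic etherification of a linear cinnamyl carbonate with an aryloxide, in which the cyclometalated iridium–phosphoramidite complex ionises 10 and steers the phenoxide to the aryl-bearing allyl terminus on one face, so that the ligand sets the (S) ether carbon (later C2), while the surplus phenol buffers the methoxide released.

Step 8
Reactants: 13 (S)-branched allyl aryl ether
Product: 15 (2S,3R)-2-(4-benzyloxy-3-methoxyphenyl)-3-(hydroxymethyl)-7-methoxy-2,3-dihydrobenzofuran-5-carbaldehyde, via primary hydroperoxide 14 (not isolated)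
Conditions: Bu3SnH (1.5 equiv, slow addition), Et3B (cat), dry air, toluene, 0 °C; then PPh3
Reagents that add atoms: dioxygen O=O
Why: Oxygenative tin-hydride radical cyclisation, in which the aryl radical from C–I abstraction closes 5-exo-trig onto the vinyl group far faster than it meets O2, through a chair-like transition state with ring C pseudo-equatorial so that C3 is set trans to C2 (3R), and the primary radical is then taken by O2 faster than by the dilute stannane, PPh3 reducing hydroperoxide 14 without touching the aldehyde.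

Step 9
Reactants: 15 hydroxymethyl dihydrobenzofuran aldehyde
Product: 16 [(2S,3R)-2-(4-benzyloxy-3-methoxyphenyl)-5-formyl-7-methoxy-2,3-dihydrobenzofuran-3-yl]methyl pivalate
Conditions: t-BuCOCl, pyridine, DMAP (cat), CH2Cl2, 0 °C to rt
Reagents that add atoms: pivaloyl chloride CC(C)(C)C(=O)Cl
Why: Acylation of the only hydroxyl group gives an ester that has no enolisable hydrogen, withstands borohydride, PBr3, the lithium enolate and nickel boride, and falls to the LiAlH4 that the end game needs anyway.

Step 10
Reactants: 16 pivalate aldehyde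
Product: 17 [(2S,3R)-2-(4-benzyloxy-3-methoxyphenyl)-5-(hydroxymethyl)-7-methoxy-2,3-dihydrobenzofuran-3-yl]methyl pivalate
Conditions: NaBH4, MeOH–THF, 0 °C
Reagents that add atoms: none
Why: Chemoselective borohydride reduction takes the aldehyde and leaves the hindered ester alone.

Step 11
Reactants: 17 benzylic alcohol
Product: 18 [(2S,3R)-2-(4-benzyloxy-3-methoxyphenyl)-5-(bromomethyl)-7-methoxy-2,3-dihydrobenzofuran-3-yl]methyl pivalate
Conditions: PBr3 (0.4 equiv), Et2O–CH2Cl2, 0 °C; NaHCO3 wash, used at once without chromatography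
Reagents that add atoms: phosphorus tribromide BrP(Br)Br
Why: Bromination of an electron-rich benzylic alcohol through its phosphite ester is fast at 0 °C, and both stereocentres are remote from the reacting carbon.

Step 12
Reactants: 7 bis(phenylthio)acetal of ring A; 5 (5R)-menthyloxybutenolide; 18 benzylic bromide of ring B
Product: 21 (3R,4R,5R)-4-[(4-benzyloxy-3-methoxyphenyl)bis(phenylthio)methyl]-3-{[(2S,3R)-2-(4-benzyloxy-3-methoxyphenyl)-7-methoxy-3-(pivaloyloxymethyl)-2,3-dihydrobenzofuran-5-yl]methyl}-5-(l-menthyloxy)dihydrofuran-2(3H)-one, via lithiated dithioacetal 19 (not isolated), via lithium lactone enolate 20 (not isolated)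
Conditions: 7 (1.3 equiv), n-BuLi (1.25 equiv), THF, −78 °C; 5 (1.2 equiv), −78 °C; then DMPU, 18 (1.0 equiv), −78 to −20 °C
Reagents that add atoms: none
Why: n-BuLi converts 7 into the sulfur-stabilised benzylic carbanion 19, which attacks C4 of 5 in a Michael addition (bond b1–b2), and the lithium enolate 20 left behind then displaces bromide from 18 by SN2 attack through C3 (bond b3–b4). The closest known reaction type is the three-component conjugate addition–enolate alkylation of 5-alkoxybutenolides with lithiated aryl dithioacetals and benzylic halides, a standard entry to dibenzylbutyrolactone lignans. No ring is closed in this step. C4 (later b2) is controlled by the C5 acetal centre, whose menthyloxy group blocks one face so that 19 arrives on the other, and C3 (later b3) is controlled by the very large aryl-bis(phenylthio)methyl group just installed, which sends 18 to the face opposite to it and so gives the (3R,4R,5R) all-trans lactone. The step needs 1,4- over 1,2-addition, which the soft, delocalised and crowded carbanion secures at −78 °C, and clean C-alkylation without proton exchange, which rests on the reactive benzylic bromide, on DMPU, on a small excess of the cheap enolate over the valuable 18, and on the absence of acidic hydrogen in 18. Because 5 is a single enantiomer, any antipode left in 18 becomes a diastereomer of 21 and can be removed at this point.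

Step 13
Reactants: 21 trisubstituted menthyloxy lactone
Product: 22 (3R,4R,5R)-4-(4-benzyloxy-3-methoxybenzyl)-3-{[(2S,3R)-2-(4-benzyloxy-3-methoxyphenyl)-7-methoxy-3-(pivaloyloxymethyl)-2,3-dihydrobenzofuran-5-yl]methyl}-5-(l-menthyloxy)dihydrofuran-2(3H)-one
Conditions: NiCl2·6H2O, NaBH4, MeOH–THF, 0 °C
Reagents that add atoms: none
Why: Reductive desulfurisation with nickel boride (Ni2B) made in the flask cleaves both benzylic C–S bonds to give the b1 methylene, spares the benzyl ethers, the pivalate, the lactone acetal and the cyclic benzylic ether, and touches no stereocentre.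

Step 14
Reactants: 22 desulfurised menthyloxy lactone
Product: 23 (2R,3R)-2-(4-benzyloxy-3-methoxybenzyl)-3-{[(2S,3R)-2-(4-benzyloxy-3-methoxyphenyl)-3-(hydroxymethyl)-7-methoxy-2,3-dihydrobenzofuran-5-yl]methyl}butane-1,4-diol
Conditions: LiAlH4, THF, 0 °C to reflux; aqueous work-up
Reagents that add atoms: none
Why: Hydride reduction of the lactone opens it to a hemiacetal alkoxide that expels menthoxide, the aldehyde so formed is reduced at once so that C2 and C5 become the two CH2OH groups without epimerisation of b2 or b3, and the pivalate is cleaved reductively in the same operation.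

Step 15
Reactants: 23 dibenzyl-protected triol
Product: 24 target, (2R,3R)-2-(4-hydroxy-3-methoxybenzyl)-3-{[(2S,3R)-2-(4-hydroxy-3-methoxyphenyl)-3-(hydroxymethyl)-7-methoxy-2,3-dihydrobenzofuran-5-yl]methyl}butane-1,4-diol
Conditions: H2 (1 atm), 10% Pd/C, EtOAc–EtOH, rt, stopped after uptake of two equivalents
Reagents that add atoms: none
Why: Catalytic hydrogenolysis of aryl benzyl ethers is much faster than that of the cyclic C2–O benzylic bond at 1 atm in a neutral solvent, so both phenols should be freed with the dihydrobenzofuran intact.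

Compound list
1 | furfural | O=Cc1ccco1 | starting material
2 | 2,3,7-trioxabicyclo[2.2.1]hept-5-ene-1-carbaldehyde (furfural endoperoxide) | O=CC12OOC(C=C1)O2 | intermediate
3 | 5-hydroxyfuran-2(5H)-one (racemic) | O=C1C=CC(O)O1 | intermediate
4 | (−)-menthol, (1R,2S,5R) | O[C@@H]1C[C@H](C)CC[C@H]1C(C)C | starting material
5 | (5R)-5-(l-menthyloxy)furan-2(5H)-one | O=C1C=C[C@H](O[C@@H]2C[C@H](C)CC[C@H]2C(C)C)O1 | intermediate
6 | 4-benzyloxy-3-methoxybenzaldehyde | COc1cc(C=O)ccc1OCc1ccccc1 | starting material
7 | 4-benzyloxy-3-methoxybenzaldehyde bis(phenylthio)acetal | COc1cc(C(Sc2ccccc2)Sc2ccccc2)ccc1OCc1ccccc1 | intermediate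
8 | ethyl (E)-3-(4-benzyloxy-3-methoxyphenyl)acrylate | CCOC(=O)/C=C/c1ccc(OCc2ccccc2)c(OC)c1 | intermediate
9 | (E)-3-(4-benzyloxy-3-methoxyphenyl)prop-2-en-1-ol | OC/C=C/c1ccc(OCc2ccccc2)c(OC)c1 | intermediate
10 | (E)-3-(4-benzyloxy-3-methoxyphenyl)prop-2-en-1-yl methyl carbonate | COC(=O)OC/C=C/c1ccc(OCc2ccccc2)c(OC)c1 | intermediate
11 | 5-iodovanillin | COc1cc(C=O)cc(I)c1O | starting material
12 | sodium 4-formyl-2-iodo-6-methoxyphenoxide | COc1cc(C=O)cc(I)c1[O-].[Na+] | intermediate
13 | 4-{[(1S)-1-(4-benzyloxy-3-methoxyphenyl)prop-2-en-1-yl]oxy}-3-iodo-5-methoxybenzaldehyde | C=C[C@@H](c1ccc(OCc2ccccc2)c(OC)c1)Oc1c(I)cc(C=O)cc1OC | intermediate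
14 | (2S,3R)-2-(4-benzyloxy-3-methoxyphenyl)-3-(hydroperoxymethyl)-7-methoxy-2,3-dihydrobenzofuran-5-carbaldehyde | O=Cc1cc(OC)c2c(c1)[C@H](COO)[C@@H](c1ccc(OCc3ccccc3)c(OC)c1)O2 | intermediate
15 | (2S,3R)-2-(4-benzyloxy-3-methoxyphenyl)-3-(hydroxymethyl)-7-methoxy-2,3-dihydrobenzofuran-5-carbaldehyde | O=Cc1cc(OC)c2c(c1)[C@H](CO)[C@@H](c1ccc(OCc3ccccc3)c(OC)c1)O2 | intermediate
16 | [(2S,3R)-2-(4-benzyloxy-3-methoxyphenyl)-5-formyl-7-methoxy-2,3-dihydrobenzofuran-3-yl]methyl pivalate | O=Cc1cc(OC)c2c(c1)[C@H](COC(=O)C(C)(C)C)[C@@H](c1ccc(OCc3ccccc3)c(OC)c1)O2 | intermediate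
17 | [(2S,3R)-2-(4-benzyloxy-3-methoxyphenyl)-5-(hydroxymethyl)-7-methoxy-2,3-dihydrobenzofuran-3-yl]methyl pivalate | OCc1cc(OC)c2c(c1)[C@H](COC(=O)C(C)(C)C)[C@@H](c1ccc(OCc3ccccc3)c(OC)c1)O2 | intermediate
18 | [(2S,3R)-2-(4-benzyloxy-3-methoxyphenyl)-5-(bromomethyl)-7-methoxy-2,3-dihydrobenzofuran-3-yl]methyl pivalate | BrCc1cc(OC)c2c(c1)[C@H](COC(=O)C(C)(C)C)[C@@H](c1ccc(OCc3ccccc3)c(OC)c1)O2 | intermediate
19 | [(4-benzyloxy-3-methoxyphenyl)bis(phenylthio)methyl]lithium | [Li]C(Sc1ccccc1)(Sc1ccccc1)c1ccc(OCc2ccccc2)c(OC)c1 | intermediate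
20 | lithium enolate of the (4R,5R) conjugate adduct | COc1cc(C(Sc2ccccc2)(Sc2ccccc2)[C@@H]3C=C(O[Li])O[C@H]3O[C@@H]2C[C@H](C)CC[C@H]2C(C)C)ccc1OCc1ccccc1 | intermediate
21 | (3R,4R,5R) all-trans menthyloxy lactone carrying rings A, B and C, with dithioacetal and pivalate | COc1cc(C(Sc2ccccc2)(Sc2ccccc2)[C@@H]([C@H](O[C@@H]2C[C@H](C)CC[C@H]2C(C)C)O5)[C@H](C5=O)Cc2cc(OC)c3c(c2)[C@H](COC(=O)C(C)(C)C)[C@@H](c2ccc(OCc4ccccc4)c(OC)c2)O3)ccc1OCc1ccccc1 | intermediate
22 | (3R,4R,5R) desulfurised menthyloxy lactone | COc1cc(C[C@@H]([C@H](O[C@@H]2C[C@H](C)CC[C@H]2C(C)C)O5)[C@H](C5=O)Cc2cc(OC)c3c(c2)[C@H](COC(=O)C(C)(C)C)[C@@H](c2ccc(OCc4ccccc4)c(OC)c2)O3)ccc1OCc1ccccc1 | intermediate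
23 | (2R,3R) triol with both phenols as benzyl ethers | COc1cc(C[C@@H](CO)[C@H](CO)Cc2cc(OC)c3c(c2)[C@H](CO)[C@@H](c2ccc(OCc4ccccc4)c(OC)c2)O3)ccc1OCc1ccccc1 | intermediate
24 | CNP0256425.1 | COc1cc(C[C@@H](CO)[C@H](CO)Cc2cc(OC)c3c(c2)[C@H](CO)[C@@H](c2ccc(O)c(OC)c2)O3)ccc1O | target

Total step count: 15. Longest linear sequence: 12 steps (6, 8, 9, 10, 13, 15, 16, 17, 18, 21, 22, 23, 24).

Steps most likely to fail

Risk 1, step 12. Alkylation of the crowded enolate may be slower than proton exchange, retro-Michael loss of the thioacetal anion, or decay of the labile bromide. As a fallback the two bond formations are uncoupled.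
- The fallback sets out from 5 and 7. The conjugate addition is run as before, but enolate 20 is quenched with aqueous NH4Cl.
- This should give the trans adduct (4R,5R)-4-[(4-benzyloxy-3-methoxyphenyl)bis(phenylthio)methyl]-5-(l-menthyloxy)dihydrofuran-2(3H)-one F1, a stable compound that can be purified.
- F1 is then deprotonated with LiN(SiMe3)2 in THF–DMPU at −78 °C and alkylated with 18 under exact stoichiometry. The same large C4 substituent directs the attack, and the route is rejoined at 21.

Risk 2, step 7. The hindered, weakly nucleophilic aryloxide may react slowly. The product is the ether of a good leaving group on an electron-rich allyl system, so it may also re-ionise on the catalyst. That would erode the enantiomeric purity and let the branched ether drift towards the linear one. As a fallback, enantiopurity is secured by classical resolution instead of catalyst control.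
- Material of whatever enantiomeric purity is taken through step 8, and the fallback sets out from 15.
- Steglich esterification with (S)-2-methoxy-2-phenylacetic acid (N,N'-dicyclohexylcarbodiimide, DMAP, CH2Cl2) should give the (2S,3R) O-methylmandelate ester F2 beside the (2R,3S) O-methylmandelate ester F3.
- The two esters are separated by crystallisation or chromatography. Methanolysis of F2 (K2CO3, MeOH) comes back to the route at 15 as a single enantiomer.

Risk 3, step 8. Hydrogen transfer to the primary radical may precede oxygen capture, or chain autoxidation of the aldehyde C–H may set in in the aerated solution. As a fallback oxygen is replaced by a persistent nitroxyl radical under argon.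
- The fallback sets out from 13. Bu3SnH and TEMPO (2,2,6,6-tetramethylpiperidin-1-oxyl), both added in portions in toluene at 70 °C, should give the same trans 5-exo cyclisation. The primary radical is trapped as the 2,2,6,6-tetramethylpiperidin-1-yl ether F4.
- Reductive N–O cleavage of F4 with Zn in AcOH–THF–H2O then frees the primary alcohol, and the route is rejoined at 15.

Further compounds
F1 | step 12 | (4R,5R)-4-[(4-benzyloxy-3-methoxyphenyl)bis(phenylthio)methyl]-5-(l-menthyloxy)dihydrofuran-2(3H)-one | COc1cc(C(Sc2ccccc2)(Sc2ccccc2)[C@@H]3CC(=O)O[C@H]3O[C@@H]2C[C@H](C)CC[C@H]2C(C)C)ccc1OCc1ccccc1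
F2 | step 7 | [(2S,3R)-2-(4-benzyloxy-3-methoxyphenyl)-5-formyl-7-methoxy-2,3-dihydrobenzofuran-3-yl]methyl (S)-2-methoxy-2-phenylacetate | O=Cc1cc(OC)c2c(c1)[C@H](COC(=O)[C@@H](OC)c1ccccc1)[C@@H](c1ccc(OCc3ccccc3)c(OC)c1)O2
F3 | step 7 | [(2R,3S)-2-(4-benzyloxy-3-methoxyphenyl)-5-formyl-7-methoxy-2,3-dihydrobenzofuran-3-yl]methyl (S)-2-methoxy-2-phenylacetate | O=Cc1cc(OC)c2c(c1)[C@@H](COC(=O)[C@@H](OC)c1ccccc1)[C@H](c1ccc(OCc3ccccc3)c(OC)c1)O2
F4 | step 8 | (2S,3R)-2-(4-benzyloxy-3-methoxyphenyl)-7-methoxy-3-{[(2,2,6,6-tetramethylpiperidin-1-yl)oxy]methyl}-2,3-dihydrobenzofuran-5-carbaldehyde | O=Cc1cc(OC)c2c(c1)[C@H](CON1C(C)(C)CCCC1(C)C)[C@@H](c1ccc(OCc3ccccc3)c(OC)c1)O2
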